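**Retrosynthetic overview**
1. The target is the 7‑O‑(4‑oxooct‑2‑enoyl) ester of bicyclic diol lactone 16; the side‑chain acid 19 comes from 2‑butylfuran.
2. Lactone ring (formed last): Dieckmann closure of a C5 propanoate onto the C3 ester (C2–C3 bond), then face‑selective hydrogenation of the enol to set C2 and C3.
3. Oxane ring (formed first): reductive etherification of the tertiary C4–OH onto a C8 methyl ketone; the C4/C5 diol comes from OsO4 on a (Z)‑enoate.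
4. The C6–C7 bond and both stereocentres come from a glycolate Ireland–Claisen [3,3] rearrangement with 1,3‑chirality transfer from (R)‑pent‑3‑en‑2‑ol, made from (R)‑but‑3‑yn‑2‑ol, the only chiral input.

Assumption: (R)‑but‑3‑yn‑2‑ol is bought as the single chiral starting material. Atom numbers C1–C9 follow the target chain (C1 lactone carbonyl, C4 quaternary carbon, C8 the ring O–CH(CH3) carbon).

**Step 1**
Reactants: 1 (R)‑but‑3‑yn‑2‑ol
Product: 2 (R)‑pent‑3‑yn‑2‑ol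
Conditions: n‑BuLi (2.1 equiv), THF, −78 °C; MeI, −78 → 20 °C
Reagents that add atoms: iodomethane CI
Why: The alkoxide/acetylide dianion is alkylated at carbon (acetylide methylation); the carbinol stereocentre is not touched.

**Step 2**
Reactants: 2 (R)‑pent‑3‑yn‑2‑ol
Product: 3 (2R,3E)‑pent‑3‑en‑2‑ol
Conditions: LiAlH4, THF, 65 °C; H2O/NaOH work‑up
Reagents that add atoms: none
Why: Hydroxyl‑directed trans‑hydroalumination of the propargylic alcohol gives only the E‑alkene.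

**Step 3**
Reactants: 3 (2R,3E)‑pent‑3‑en‑2‑ol
Product: 4 (2R,3E)‑pent‑3‑en‑2‑yl (benzyloxy)acetate
Conditions: BnOCH2COCl, Et3N, DMAP (cat.), CH2Cl2, 0 °C
Reagents that add atoms: (benzyloxy)acetyl chloride O=C(Cl)COCc1ccccc1
Why: Simple O‑acylation with retention at the carbinol carbon.

**Step 4 (key step)**
Reactants: 4 (2R,3E)‑pent‑3‑en‑2‑yl (benzyloxy)acetate
Product: 6 (2R,3S,4E)‑2‑(benzyloxy)‑3‑methylhex‑4‑enoic acid, via (Z)‑silyl ketene acetal 5 (not isolated)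
Conditions: LiN(iPr)2, THF, −78 °C; Me3SiCl, Et3N; −78 → 25 °C; aq. HCl
Reagents that add atoms: none
Why: Ireland–Claisen [3,3]‑sigmatropic rearrangement of the chelated (Z)‑glycolate ketene acetal through a chair with the carbinol methyl equatorial forms the C6–C7 bond, transfers the carbinol chirality suprafacially to C6 and C7 (2,3‑syn from the E‑alkene) and leaves an E‑propenyl group.

**Step 5**
Reactants: 6 (2R,3S,4E)‑2‑(benzyloxy)‑3‑methylhex‑4‑enoic acid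
Product: 7 (3R,4S,5E)‑3‑(benzyloxy)‑4‑methylhept‑5‑en‑2‑one
Conditions: MeLi (2.5 equiv), Et2O, −78 → 0 °C; aq. NH4Cl
Reagents that add atoms: methyllithium [Li]C
Why: Methyllithium adds to the lithium carboxylate to give a stable gem‑diolate that collapses to the methyl ketone only on work‑up (acid‑to‑ketone conversion); C6 and C7 are untouched.

**Step 6**
Reactants: 7 (3R,4S,5E)‑3‑(benzyloxy)‑4‑methylhept‑5‑en‑2‑one
Product: 8 (2R,3R)‑3‑(benzyloxy)‑2‑methyl‑4‑oxopentanal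
Conditions: O3, CH2Cl2, −78 °C; Me2S; used crude and cold
Reagents that add atoms: ozone [O-][O+]=O
Why: Ozonolysis with reductive work‑up cleaves the propenyl group to the C5 aldehyde; no stereocentre is involved.

**Step 7**
Reactants: 8 (2R,3R)‑3‑(benzyloxy)‑2‑methyl‑4‑oxopentanal
Product: 9 methyl (2Z,4S,5R)‑5‑(benzyloxy)‑2,4‑dimethyl‑6‑oxohept‑2‑enoate
Conditions: (CF3CH2O)2P(O)CH(CH3)CO2CH3, KN(SiMe3)2, 18‑crown‑6, THF, −78 °C
Reagents that add atoms: methyl 2‑[bis(2,2,2‑trifluoroethoxy)phosphoryl]propanoate COC(=O)C(C)P(=O)(OCC(F)(F)F)OCC(F)(F)F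
Why: Still–Gennari olefination gives the (Z)‑trisubstituted enoate, and the aldehyde reacts in preference to the ketone.

**Step 8**
Reactants: 9 methyl (2Z,4S,5R)‑5‑(benzyloxy)‑2,4‑dimethyl‑6‑oxohept‑2‑enoate
Product: 10 methyl (2S,3S,4S,5R)‑5‑(benzyloxy)‑2,3‑dihydroxy‑2,4‑dimethyl‑6‑oxoheptanoate
Conditions: OsO4 (5 mol %), NMO, acetone–H2O, 20 °C, neutral
Reagents that add atoms: N‑methylmorpholine N‑oxide C[N+]1([O-])CCOCC1; water O
Why: Upjohn syn‑dihydroxylation; A(1,3) strain of the Z‑enoate holds the C6–H in the alkene plane so OsO4 adds anti to the C7 branch, giving C5–OH syn to the C6 methyl and, by syn addition to the Z‑alkene, the C4/C5 anti diol.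

**Step 9**
Reactants: 10 methyl (2S,3S,4S,5R)‑5‑(benzyloxy)‑2,3‑dihydroxy‑2,4‑dimethyl‑6‑oxoheptanoate
Product: 11 methyl (2S,3S,4S,5R)‑5‑(benzyloxy)‑2‑hydroxy‑2,4‑dimethyl‑6‑oxo‑3‑(propanoyloxy)heptanoate
Conditions: (EtCO)2O, Et3N, DMAP (cat.), CH2Cl2, 0 °C
Reagents that add atoms: propanoic anhydride CCC(=O)OC(=O)CC
Why: DMAP‑catalysed acylation takes the secondary hydroxyl and leaves the tertiary one; the ester blocks five‑ring ketal formation at O5 and is the later Dieckmann nucleophile.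

**Step 10**
Reactants: 11 methyl (2S,3S,4S,5R)‑5‑(benzyloxy)‑2‑hydroxy‑2,4‑dimethyl‑6‑oxo‑3‑(propanoyloxy)heptanoate
Product: 13 methyl (2S,3S,4R,5R,6S)‑5‑(benzyloxy)‑2,4,6‑trimethyl‑3‑(propanoyloxy)oxane‑2‑carboxylate, via cyclic hemiketal 12 (not isolated)
Conditions: Et3SiH, Me3SiOTf (cat.), CH2Cl2, −78 → −20 °C
Reagents that add atoms: none
Why: Reductive etherification: the tertiary hydroxyl and the C8 ketone give a six‑membered oxocarbenium ion that takes hydride axially, so the C8 methyl ends equatorial (all ring substituents equatorial, C4 methyl axial).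

**Step 11**
Reactants: 13 methyl (2S,3S,4R,5R,6S)‑5‑(benzyloxy)‑2,4,6‑trimethyl‑3‑(propanoyloxy)oxane‑2‑carboxylate
Product: 14 (4aS,6S,7R,8R,8aS)‑7‑(benzyloxy)‑4‑hydroxy‑3,4a,6,8‑tetramethyl‑6,7,8,8a‑tetrahydro‑4aH‑pyrano[3,2‑b]pyran‑2‑one (enol form of the 3‑oxo lactone)
Conditions: LiN(SiMe3)2 (2.5 equiv), THF, −78 → 0 °C; aq. HCl
Reagents that add atoms: none
Why: Dieckmann (intramolecular Claisen) condensation: the propanoate enolate acylates the neighbouring non‑enolisable methyl ester and closes the trans‑fused six‑membered lactone.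

**Step 12**
Reactants: 14 enol lactone
Product: 16 (3R,4S,4aR,6S,7R,8R,8aS)‑4,7‑dihydroxy‑3,4a,6,8‑tetramethylhexahydro‑2H,5H‑pyrano[3,2‑b]pyran‑2‑one, via 7‑O‑benzyl hydroxy lactone 15 (not isolated)
Conditions: H2 (50 bar), Ni (Raney), EtOAc, 25 °C; then H2 (1 bar), Pd(OH)2/C, EtOH
Reagents that add atoms: none
Why: Heterogeneous syn‑hydrogenation of the enol C2=C3 from the face opposite the axial C4 methyl places 2‑CH3 and 3‑OH cis to it (the all‑cis outcome known for 3‑alkyl‑4‑hydroxy‑dihydropyranones); hydrogenolysis then removes the benzyl ether.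

**Step 13**
Reactants: 17 2‑butylfuran
Product: 19 (2E)‑4‑oxooct‑2‑enoic acid, via (E)‑4‑oxooct‑2‑enal 18 (not isolated)
Conditions: NBS, NaHCO3, acetone–H2O, −15 °C; pyridine, 20 °C; then NaClO2, NaH2PO4, 2‑methylbut‑2‑ene, t‑BuOH–H2O
Reagents that add atoms: water O; sodium chlorite [Na+].[O-]Cl=O
Why: Oxidative furan ring opening gives the ene‑dicarbonyl, pyridine isomerises Z to E, and Pinnick oxidation converts the aldehyde to the acid.

**Step 14**
Reactants: 16 diol lactone; 19 (2E)‑4‑oxooct‑2‑enoic acid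
Product: 20 Botcinin I, (3R,4S,4aR,6S,7R,8R,8aS)‑4‑hydroxy‑3,4a,6,8‑tetramethyl‑2‑oxohexahydro‑2H,5H‑pyrano[3,2‑b]pyran‑7‑yl (2E)‑4‑oxooct‑2‑enoate
Conditions: 2‑methyl‑6‑nitrobenzoic anhydride (MNBA), Et3N, DMAP (cat.), CH2Cl2, 20 °C
Reagents that add atoms: none
Why: Shiina mixed‑anhydride esterification should take the equatorial 7‑OH in preference to the 3‑OH, which is flanked by the quaternary C4; mild base limits C2 epimerisation.

**Compound list**
1 | (R)‑but‑3‑yn‑2‑ol | C[C@@H](O)C#C | starting material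
2 | (R)‑pent‑3‑yn‑2‑ol | C[C@@H](O)C#CC | intermediate
3 | (2R,3E)‑pent‑3‑en‑2‑ol | C[C@@H](O)/C=C/C | intermediate
4 | (2R,3E)‑pent‑3‑en‑2‑yl (benzyloxy)acetate | C[C@@H](OC(=O)COCc1ccccc1)/C=C/C | intermediate
5 | (Z)‑O‑trimethylsilyl ketene acetal of 4 (OBn cis to OSi) | C[C@@H](O/C(O[Si](C)(C)C)=C/OCc1ccccc1)/C=C/C | intermediate (not isolated)
6 | (2R,3S,4E)‑2‑(benzyloxy)‑3‑methylhex‑4‑enoic acid | OC(=O)[C@H](OCc1ccccc1)[C@@H](C)/C=C/C | intermediate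
7 | (3R,4S,5E)‑3‑(benzyloxy)‑4‑methylhept‑5‑en‑2‑one | CC(=O)[C@H](OCc1ccccc1)[C@@H](C)/C=C/C | intermediate
8 | (2R,3R)‑3‑(benzyloxy)‑2‑methyl‑4‑oxopentanal | CC(=O)[C@H](OCc1ccccc1)[C@@H](C)C=O | intermediate
9 | methyl (2Z,4S,5R)‑5‑(benzyloxy)‑2,4‑dimethyl‑6‑oxohept‑2‑enoate | CC(=O)[C@H](OCc1ccccc1)[C@@H](C)/C=C(/C)C(=O)OC | intermediate
10 | methyl (2S,3S,4S,5R)‑5‑(benzyloxy)‑2,3‑dihydroxy‑2,4‑dimethyl‑6‑oxoheptanoate | CC(=O)[C@H](OCc1ccccc1)[C@@H](C)[C@H](O)[C@](C)(O)C(=O)OC | intermediate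
11 | methyl (2S,3S,4S,5R)‑5‑(benzyloxy)‑2‑hydroxy‑2,4‑dimethyl‑6‑oxo‑3‑(propanoyloxy)heptanoate | CC(=O)[C@H](OCc1ccccc1)[C@@H](C)[C@H](OC(=O)CC)[C@](C)(O)C(=O)OC | intermediate
12 | methyl (2S,3S,4S,5R)‑5‑(benzyloxy)‑6‑hydroxy‑2,4,6‑trimethyl‑3‑(propanoyloxy)oxane‑2‑carboxylate (cyclic hemiketal, both C6 anomers) | c1ccccc1CO[C@@H]1[C@@H](C)[C@H](OC(=O)CC)[C@@](C)(C(=O)OC)OC1(C)O | intermediate (not isolated)
13 | methyl (2S,3S,4R,5R,6S)‑5‑(benzyloxy)‑2,4,6‑trimethyl‑3‑(propanoyloxy)oxane‑2‑carboxylate | c1ccccc1CO[C@@H]1[C@@H](C)[C@H](OC(=O)CC)[C@@](C)(C(=O)OC)O[C@H]1C | intermediate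
14 | (4aS,6S,7R,8R,8aS)‑7‑(benzyloxy)‑4‑hydroxy‑3,4a,6,8‑tetramethyl‑6,7,8,8a‑tetrahydro‑4aH‑pyrano[3,2‑b]pyran‑2‑one | c1ccccc1CO[C@@H]1[C@@H](C)[C@@H]2OC(=O)C(C)=C(O)[C@@]2(C)O[C@H]1C | intermediate
15 | (3R,4S,4aR,6S,7R,8R,8aS)‑7‑(benzyloxy)‑4‑hydroxy‑3,4a,6,8‑tetramethylhexahydro‑2H,5H‑pyrano[3,2‑b]pyran‑2‑one | c1ccccc1CO[C@@H]1[C@@H](C)[C@@H]2OC(=O)[C@H](C)[C@H](O)[C@@]2(C)O[C@H]1C | intermediate (not isolated)
16 | (3R,4S,4aR,6S,7R,8R,8aS)‑4,7‑dihydroxy‑3,4a,6,8‑tetramethylhexahydro‑2H,5H‑pyrano[3,2‑b]pyran‑2‑one | O[C@@H]1[C@@H](C)[C@@H]2OC(=O)[C@H](C)[C@H](O)[C@@]2(C)O[C@H]1C | intermediate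
17 | 2‑butylfuran | CCCCc1ccco1 | starting material
18 | (2E)‑4‑oxooct‑2‑enal | CCCCC(=O)/C=C/C=O | intermediate (not isolated)
19 | (2E)‑4‑oxooct‑2‑enoic acid | CCCCC(=O)/C=C/C(=O)O | intermediate
20 | Botcinin I | CCCCC(=O)/C=C/C(=O)O[C@@H]1[C@@H](C)[C@@H]2OC(=O)[C@H](C)[C@H](O)[C@@]2(C)O[C@H]1C | target

**Totals**
Total step count: 14. Longest linear sequence: 13 (steps 1–12 and 14).

**Three steps most likely to fail, each with a fallback**

Step 8 (dihydroxylation). C4 and C5 both depend on OsO4 choosing the face anti to the C7 branch on a hindered, electron‑poor enoate. The product can also drift into ketals with the C8 ketone. The fallback sets out from aldehyde 8 and comes back at 11. Aldehyde 8 is added at −78 °C to the lithium enolate (LiN(iPr)2) of (2R,5R)‑2‑tert‑butyl‑5‑methyl‑1,3‑dioxolan‑4‑one, made from D‑lactic acid and pivalaldehyde. C4 is then fixed by the lactic acid carbon (attack anti to tert‑butyl) and not by approach to an alkene, at the cost of a second bought stereocentre. C5 relies on Felkin addition and must be checked. This gives the aldol adduct (2R,5S)‑5‑[(1S,2S,3R)‑3‑(benzyloxy)‑1‑hydroxy‑2‑methyl‑4‑oxopentyl]‑2‑tert‑butyl‑5‑methyl‑1,3‑dioxolan‑4‑one F1. Propanoylation of its secondary hydroxyl gives the propanoate F2. CSA in methanol then opens the acylal to the methyl ester and tertiary alcohol, which is 11.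

Step 11 (Dieckmann closure onto the hindered α‑alkoxy ester). The fallback sets out from diol 10 and comes back at 14, generating the enolate reductively from an α‑bromo ester. Diol 10 is acylated with 2‑bromopropanoyl bromide/pyridine to methyl (2S,3S,4S,5R)‑5‑(benzyloxy)‑3‑[(2‑bromopropanoyl)oxy]‑2‑hydroxy‑2,4‑dimethyl‑6‑oxoheptanoate F3. Reductive etherification as in step 10 gives methyl (2S,3S,4R,5R,6S)‑5‑(benzyloxy)‑3‑[(2‑bromopropanoyl)oxy]‑2,4,6‑trimethyloxane‑2‑carboxylate F4. SmI2 in THF at −78 °C then forms the samarium enolate, which acylates the neighbouring ester (Reformatsky‑type cyclisation) to give 14.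

Step 14 (site‑selective acylation of 7‑OH next to a free 3‑OH, with a base‑sensitive C2). The fallback sets out from 14 and comes back at 20, using orthogonal protection. Hydrogenation of 14 over Ni alone stops at the benzyl ether 15, which is isolated. Et3SiOTf/2,6‑lutidine gives the 7‑O‑benzyl 3‑O‑triethylsilyl lactone F5. H2 with Pd(OH)2/C gives the 3‑O‑triethylsilyl 7‑hydroxy lactone F6. MNBA esterification with 19 gives the 3‑O‑triethylsilyl ether of the target F7. HF·pyridine then releases 20.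

**Further compounds**
F1 | step 8 | (2R,5S)‑5‑[(1S,2S,3R)‑3‑(benzyloxy)‑1‑hydroxy‑2‑methyl‑4‑oxopentyl]‑2‑tert‑butyl‑5‑methyl‑1,3‑dioxolan‑4‑one | C[C@@]1([C@@H](O)[C@H](C)[C@@H](OCc2ccccc2)C(C)=O)O[C@@H](C(C)(C)C)OC1=O
F2 | step 8 | (2R,5S)‑5‑[(1S,2S,3R)‑3‑(benzyloxy)‑2‑methyl‑4‑oxo‑1‑(propanoyloxy)pentyl]‑2‑tert‑butyl‑5‑methyl‑1,3‑dioxolan‑4‑one | C[C@@]1([C@@H](OC(=O)CC)[C@H](C)[C@@H](OCc2ccccc2)C(C)=O)O[C@@H](C(C)(C)C)OC1=O
F3 | step 11 | methyl (2S,3S,4S,5R)‑5‑(benzyloxy)‑3‑[(2‑bromopropanoyl)oxy]‑2‑hydroxy‑2,4‑dimethyl‑6‑oxoheptanoate | CC(=O)[C@H](OCc1ccccc1)[C@@H](C)[C@H](OC(=O)C(C)Br)[C@](C)(O)C(=O)OC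
F4 | step 11 | methyl (2S,3S,4R,5R,6S)‑5‑(benzyloxy)‑3‑[(2‑bromopropanoyl)oxy]‑2,4,6‑trimethyloxane‑2‑carboxylate | c1ccccc1CO[C@@H]1[C@@H](C)[C@H](OC(=O)C(C)Br)[C@@](C)(C(=O)OC)O[C@H]1C
F5 | step 14 | 7‑O‑benzyl 3‑O‑triethylsilyl derivative of 16 | c1ccccc1CO[C@@H]1[C@@H](C)[C@@H]2OC(=O)[C@H](C)[C@H](O[Si](CC)(CC)CC)[C@@]2(C)O[C@H]1C
F6 | step 14 | 3‑O‑triethylsilyl derivative of 16 | O[C@@H]1[C@@H](C)[C@@H]2OC(=O)[C@H](C)[C@H](O[Si](CC)(CC)CC)[C@@]2(C)O[C@H]1C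
F7 | step 14 | 3‑O‑triethylsilyl ether of 20 | CCCCC(=O)/C=C/C(=O)O[C@@H]1[C@@H](C)[C@@H]2OC(=O)[C@H](C)[C@H](O[Si](CC)(CC)CC)[C@@]2(C)O[C@H]1C
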